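The constants belong to no real substance; the run is a simulation.

The balance of G is my invariant: a G that has gone has left either through the catalysed step on D, towards Z, or through the uncatalysed leak to L, so the share of Z is the outcome of a race between two exits.

    Q + D ⇌ X + D, rate k1*[D]*[Q] forward; the back reaction follows from the equilibrium constant (K1 = 1.0, k1 = 0.0060 M⁻¹ s⁻¹, Ea1 = 53.0 kJ mol⁻¹, ΔH1 = −22.0 kJ mol⁻¹)
    G → L (k2 = 8.2 × 10⁻⁵ s⁻¹, Ea2 = 96.0 kJ mol⁻¹)
    G + D ⇌ Z + D, rate k3*[G]*[D] forward; the back reaction follows from the equilibrium constant (K3 = 11, k3 = 0.26 M⁻¹ s⁻¹, Ea3 = 41.0 kJ mol⁻¹, ΔH3 = −45.0 kJ mol⁻¹)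
    D → E (k4 = 1.9 × 10⁻⁴ s⁻¹, Ea4 = 84.0 kJ mol⁻¹)
    Z + D ⇌ Q + D, rate k5*[D]*[Z] forward; the back reaction follows from the equilibrium constant (K5 = 3.4, k5 = 0.019 M⁻¹ s⁻¹, Ea5 = 70.0 kJ mol⁻¹, ΔH5 = −81.0 kJ mol⁻¹)
    (constants at 25 °C)

in all of them: G 0.015 M; D 5 mol%; time 3.0 h
- violet: temperature 45 °C
- amber: temperature 65 °C
- red: temperature 5 °C
- blue: temperature 25 °C

* the flask with the highest share of Z in all that became Z or Q or X or L ("all alike" if they lie within 1.5 percentage points) (violet / amber / red / blue / all alike)
* share of Z in all that became Z or Q or X or L, violet
* share of Z in all that became Z or Q or X or L, amber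
* share of Z in all that became Z or Q or X or L, red
* share of Z in all that became Z or Q or X or L, blue

- the constants hold at 25 °C; other temperatures follow from the activation energies and enthalpies

The catalysed exit opens at its rate constant times the D charged, but it fades, for D dies to E, a form outside the working round (catalyst deactivation), while the leak thins the G. Leaving aside the G that the catalysed exit itself consumes, the catalysed flow falls at the sum of two first-order constants, and summing it over that joint lifetime folds the givens into one number, the reach, which I read as the odds of the catalysed exit against the leak and not as an amount of G taken per G charged: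

reach = catalysed constant × D charged / (leak constant + death constant)

share of Z ≈ reach / (1 + reach)

I take amber first. The equilibrium constant of the Z-to-Q step, 0.0713 there against 3.4 at the reference temperature, serves me as a thermometer for shifting the rate constants:

catalysed exit 0.00138 s⁻¹, leak 0.00800 s⁻¹, death of D 0.0105 s⁻¹

reach 0.0747, share 6.95%

Amber's 3.0 h spans 113 lifetimes of D, so the number applies there.

One number is not enough, though, for it assumes that D has died. Red spans 0.179 of a lifetime of D, less than one, so the death term drops out of red's race. What remains is the selectivity factor, catalysed exit over leak: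

11.7, share 92.1%

Blue lies between these cases. Its reach is 0.717, a share of 41.8%, but only 2.05 lifetimes of D pass, and its opening ratio of 2.38 is higher than its reach, so I expect blue above that figure. I commit to red first, and I reckon no number for violet.

The forecast also names red, with 91% there, 55% in blue, 17.8% in violet and 6.8% in amber, on the ground that “cold keeps the catalyst alive and lets it win”.

The flask puts red first at 90.6%, with blue at 53.2%, violet at 17.5% and amber at 6.55%, each inside the forecast's range. With the conversion of G into L struck out, amber's share stands at 98.3%. Amber's reach of 0.0747 is proportional to the D charged, so the neighbour of amber charged with 0.037 M of G, at the same loading and time, has a reach of 0.184 and a reckoned share of 15.5%. That neighbour gives 13.6%, with 85.8% of its G ending as L.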